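**Retrosynthetic overview**
1. Target 9 ⇐ tribromo ketal 8 by one global hydrogenolysis (three C–Br blocking groups and one catechol ketal removed together).
2. 8 ⇐ o-quinone 5 + phenol 3, joined first through a C–O bond (ring-A phenol oxygen onto the C4' carbonyl, hemiketal 6); a [3,3] shift then relays this bond to the C6'–C6 biaryl bond.
3. 5 ⇐ 6,8-dibromo-(+)-catechin 4 (ring A silenced); 3 ⇐ (+)-catechin 1 via catechol ketal 2 and C8 bromination (leaves C6 as the only free ortho carbon).
4. No ring is built: both chroman systems (rings A and C), both rings B and all four stereocentres (2R,3S in each unit) come intact from (+)-catechin.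

Assumption: the target SMILES gives no descriptor for the C6'–C6 biaryl axis, so it is treated as not configurationally fixed; locants follow flavan numbering.

**Route**

Step 1
Reactants: 1 (+)-catechin
Product: 2 3',4'-O-diphenylmethylene-(+)-catechin
Conditions: Ph2CCl2 (1.3 equiv), K2CO3 (2.5 equiv), MeCN, Ar, rt, 16 h
Reagents that add atoms: dichlorodiphenylmethane, ClC(Cl)(c1ccccc1)c1ccccc1
Why: Catechol ketalisation (double O-alkylation): only the ortho-dihydroxy pair of ring B can close the five-membered 2,2-diphenyl-1,3-benzodioxole, singly alkylated ring-A phenols revert on aqueous work-up, and neither stereocentre is touched.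

Step 2
Reactants: 2 3',4'-O-diphenylmethylene-(+)-catechin
Product: 3 8-bromo-3',4'-O-diphenylmethylene-(+)-catechin
Conditions: NBS (1.0 equiv), THF, −78 → −40 °C, dark
Reagents that add atoms: N-bromosuccinimide, O=C1CCC(=O)N1Br
Why: Electrophilic aromatic bromination goes to the free phloroglucinol-type ring A and there preferentially to C8 (para to 5-OH, less hindered than C6 between two hydroxyls); minor 6-bromo and 6,8-dibromo products are removed by chromatography and the stereocentres are untouched.

Step 3
Reactants: 1 (+)-catechin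
Product: 4 6,8-dibromo-(+)-catechin
Conditions: NBS (2.05 equiv), THF, −78 → 0 °C, dark
Reagents that add atoms: N-bromosuccinimide, O=C1CCC(=O)N1Br
Why: Exhaustive electrophilic aromatic bromination of the two ring-A CH positions, which are far more nucleophilic than any ring-B carbon, leaves the future electrophile without a free carbon nucleophile on ring A; stereocentres untouched.

Step 4
Reactants: 4 6,8-dibromo-(+)-catechin; 3 8-bromo-3',4'-O-diphenylmethylene-(+)-catechin (1.5 equiv)
Product: 8 diphenylmethylene-protected tribromo dimer, via ring-B o-quinone 5 (not isolated), via O5-linked hemiketal 6 (not isolated), via bis-dienone tautomer 7 (not isolated)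
Conditions: a) 4, Ag2O (2 equiv), Na2SO4, MeCN, −20 °C, 10 min, cold filtration through Celite; b) filtrate added over 1 h to 3, (PhO)2P(O)OH (10 mol %), 4 Å MS, CH2Cl2/MeCN 3:1, −40 → 0 °C, Ar
Reagents that add atoms: none
Why: Proposed new method: a Brønsted-acid-catalysed O-tethered quinone arylation in which the two halves are united through a C–O bond — a ring-A phenol oxygen of 3 adds to the acid-activated C4' carbonyl of o-quinone 5 to give hemiketal 6, an allyl aryl ether embedded in a dienone, which undergoes a charge-accelerated aromatic-Claisen-type [3,3] shift (O–C4' broken, C6–C6' made) to 7, and double tautomerisation of 7 to a catechol and a phenol makes the sequence irreversible; the tether dictates regiochemistry (from C4' only C6' is reachable, a C3' hemiketal leads only to quaternary C1' and reverts, and on 3 the only free ortho carbon is C6 because C4a is quaternary and C8 carries bromine, so a 7-O hemiketal converges on C6 as well), no stereocentre is formed or touched, and the closest known reaction type is the acid-catalysed coupling of preformed p-quinone monoketals with naphthols or phenols through a mixed ketal and [3,3]-sigmatropic rearrangement, here extended to a free o-quinone hemiketal and a phloroglucinol-type flavan ring.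

Step 5
Reactants: 8 diphenylmethylene-protected tribromo dimer
Product: 9 target
Conditions: H2 (1 atm), Pd(OH)2/C (20 wt %), NaOAc (3.5 equiv), THF/MeOH 1:1, rt, 12 h; filtration under Ar, Sephadex LH-20
Reagents that add atoms: none
Why: Heterogeneous palladium hydrogenolysis cleaves the three aryl C–Br bonds (HBr buffered by acetate) and the doubly benzylic C–O bonds of the diphenylmethylene ketal in one operation, while the flavan C2–O1 bond and the four stereocentres survive as in standard catechin deprotections.

**Compound list**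

1 | (+)-catechin, (2R,3S)-2-(3,4-dihydroxyphenyl)chromane-3,5,7-triol | Oc1cc(O)c2c(c1)O[C@H](c1ccc(O)c(O)c1)[C@@H](O)C2 | starting material
2 | 3',4'-O-diphenylmethylene-(+)-catechin, (2R,3S)-2-(2,2-diphenyl-1,3-benzodioxol-5-yl)chromane-3,5,7-triol | Oc1cc(O)c2c(c1)O[C@H](c1ccc3OC(c4ccccc4)(c4ccccc4)Oc3c1)[C@@H](O)C2 | intermediate
3 | 8-bromo-3',4'-O-diphenylmethylene-(+)-catechin, (2R,3S)-8-bromo-2-(2,2-diphenyl-1,3-benzodioxol-5-yl)chromane-3,5,7-triol | Oc1cc(O)c2c(c1Br)O[C@H](c1ccc3OC(c4ccccc4)(c4ccccc4)Oc3c1)[C@@H](O)C2 | intermediate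
4 | 6,8-dibromo-(+)-catechin, (2R,3S)-6,8-dibromo-2-(3,4-dihydroxyphenyl)chromane-3,5,7-triol | Oc1c(Br)c(O)c2c(c1Br)O[C@H](c1ccc(O)c(O)c1)[C@@H](O)C2 | intermediate
5 | ring-B o-quinone of 4, 4-[(2R,3S)-6,8-dibromo-3,5,7-trihydroxychroman-2-yl]cyclohexa-3,5-diene-1,2-dione (formed in the flask, not isolated) | Oc1c(Br)c(O)c2c(c1Br)O[C@H](C1=CC(=O)C(=O)C=C1)[C@@H](O)C2 | intermediate
6 | hemiketal from addition of the 5-OH of 3 to the C4' carbonyl of 5, drawn as the 5-O isomer, C4' epimers (formed in the flask, not isolated) | Oc1c(Br)c(O)c2c(c1Br)O[C@H](C1=CC(=O)C(O)(Oc3cc(O)c(Br)c4O[C@H](c5ccc6OC(c7ccccc7)(c7ccccc7)Oc6c5)[C@@H](O)Cc34)C=C1)[C@@H](O)C2 | intermediate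
7 | [3,3]-shift product, C6'–C6 bonded bis-dienone tautomer of 8, transient sp3 centres C6' and C6 unassigned (formed in the flask, not isolated) | Oc1c(Br)c(O)c2c(c1Br)O[C@H](C1=CC(=O)C(O)=CC1C1C(=O)C3=C(O[C@H](c4ccc5OC(c6ccccc6)(c6ccccc6)Oc5c4)[C@@H](O)C3)C(Br)=C1O)[C@@H](O)C2 | intermediate
8 | (2R,3S)-6,8-dibromo-2-{2-[(2R,3S)-8-bromo-2-(2,2-diphenyl-1,3-benzodioxol-5-yl)-3,5,7-trihydroxychroman-6-yl]-4,5-dihydroxyphenyl}chromane-3,5,7-triol | Oc1c(Br)c(O)c2c(c1Br)O[C@H](c1cc(O)c(O)cc1-c1c(O)c(Br)c3c(c1O)C[C@H](O)[C@@H](c1ccc4OC(c5ccccc5)(c5ccccc5)Oc4c1)O3)[C@@H](O)C2 | intermediate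
9 | (2R,3S)-2-{2-[(2R,3S)-2-(3,4-dihydroxyphenyl)-3,5,7-trihydroxychroman-6-yl]-4,5-dihydroxyphenyl}chromane-3,5,7-triol | Oc1cc(O)c2c(c1)O[C@H](c1cc(O)c(O)cc1-c1c(O)cc3c(c1O)C[C@H](O)[C@@H](c1ccc(O)c(O)c1)O3)[C@@H](O)C2 | target

**Totals**

Total step count: 5. Longest linear sequence: 4 steps (1 → 2 → 3 → 8 → 9).

**Steps most likely to fail**

Step 4 (the proposed new step). The risks are:
- the short lifetime of quinone 5, whose tautomerisation to a quinone methide would erode C2;
- redox exchange between 5 and the new catechol of 8, leading to over-oxidation;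
- competing oxa-Michael ether formation;
- ipso attack at C8–Br.

Fallback, known chemistry: drop the acid-catalysed tether and make the C6'–C6 bond by the uncatalysed conjugate addition of a phloroglucinol-type ring carbon to a catechol o-quinone, the reaction by which B-type dehydrodicatechins arise. Compound 4 is oxidised with NaIO4 (1.0 equiv) in acetone/aqueous acetate buffer (pH 5.5) at 0 °C in the presence of 3 (3 equiv). C6 of 3 (C8 blocked) adds as a carbon nucleophile to C6' of 5 and the adduct enolises. The fallback sets out from 3 and 4 and comes back at 8, with a lower yield expected; new compounds on its way: none F0.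

Step 2 (C8 versus C6 bromination of a free ring A). Fallback: let protecting groups enforce the regiochemistry. Starting from 2, silylation with TBSCl/imidazole in DMF gives 3,5,7-tris-O-TBS-3',4'-O-diphenylmethylene-(+)-catechin F1. NBS in CH2Cl2 at −78 °C then brominates C8 only, because C6 is shielded by two flanking silyloxy groups, giving 8-bromo-3,5,7-tris-O-TBS-3',4'-O-diphenylmethylene-(+)-catechin F2. Bu4NF/AcOH in THF at 0 °C removes the silyl groups and the sequence comes back at 3.

Step 5 (incomplete ketal hydrogenolysis next to three C–Br bonds, air-sensitive product). Fallback: separate the two deprotections and change the ketal cleavage to hydrolysis. Starting from 8, AcOH/H2O 4:1 at 80 °C hydrolyses the ketal to the tribromo dimer F3. Hydrodebromination with H2, Pd/C and NaOAc in MeOH then comes back at 9.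

**Further compounds**

F0 | step 4 | none | none
F1 | step 2 | 3,5,7-tris-O-TBS-3',4'-O-diphenylmethylene-(+)-catechin | CC(C)(C)[Si](C)(C)Oc1cc(O[Si](C)(C)C(C)(C)C)c2c(c1)O[C@H](c1ccc3OC(c4ccccc4)(c4ccccc4)Oc3c1)[C@@H](O[Si](C)(C)C(C)(C)C)C2
F2 | step 2 | 8-bromo-3,5,7-tris-O-TBS-3',4'-O-diphenylmethylene-(+)-catechin | CC(C)(C)[Si](C)(C)Oc1cc(O[Si](C)(C)C(C)(C)C)c2c(c1Br)O[C@H](c1ccc3OC(c4ccccc4)(c4ccccc4)Oc3c1)[C@@H](O[Si](C)(C)C(C)(C)C)C2
F3 | step 5 | tribromo dimer | Oc1c(Br)c(O)c2c(c1Br)O[C@H](c1cc(O)c(O)cc1-c1c(O)c(Br)c3c(c1O)C[C@H](O)[C@@H](c1ccc(O)c(O)c1)O3)[C@@H](O)C2
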